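**Retrosynthetic overview**
1. The pyridine ring is closed last. The C1=N and N–C3 bonds come from an ortho-alkynyl aryl methyl ketone and ammonia, and the alkyne comes from an aryl triflate by Sonogashira coupling.
2. The biaryl bond (C7–C8') is made by Suzuki coupling of a naphthyl boronate with an aryl iodide that already carries the triflate. The iodide reacts first.
3. The iodo triflate comes from a symmetrical dihydroxyacetophenone by mono-iodination and then triflation of the less hindered hydroxyl.
4. Naphthalene ring B (the methyl-bearing ring) is built onto a bromoanisole (ring A) by aryne/dienolate annulation. The surviving bromine marks the later boron site. O-methylation and borylation follow.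
5. Order of ring formation: naphthalene ring B, then the biaryl bond, then the pyridine ring. Both benzene rings are bought.

Assumption: the SMILES has no stereodescriptor and the molecule has no stereocentre. Its 7,8'-axis is flanked only by OH, H and a peri C–H, so I take it as configurationally labile at room temperature and make the target as the single achiral compound drawn.

Step 1
Reactants: 1 3-methylbut-2-enoyl chloride; 2 diethylamine
Product: 3 N,N-diethyl-3-methylbut-2-enamide
Conditions: 2 (1.1 equiv), 2 M aq NaOH, CH2Cl2, 0 °C → rt
Reagents that add atoms: none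
Why: Schotten–Baumann N-acylation, in which the secondary amine attacks the acid chloride far faster than hydroxide does and NaOH only takes up the HCl; no stereocentre is formed.

Step 2
Reactants: 3 N,N-diethyl-3-methylbut-2-enamide; 4 2,4-dibromoanisole (2,4-dibromo-1-methoxybenzene)
Product: 7 5-bromo-8-methoxy-3-methylnaphthalen-1-ol, via lithium dienolate 5 (not isolated), via aryne 6 (not isolated)
Conditions: LiN(iPr)2 (3.5 equiv), THF, −78 °C; 3 (1.5 equiv); then 4 (1.0 equiv), −78 → 0 °C; 1 M HCl work-up
Reagents that add atoms: none
Why: Aryne annulation (formal [4+2] of a dienolate with a benzyne), in which LiN(iPr)2 turns 3 into 5 and removes H-3 of 4 (the proton between the two bromines), LiBr is lost on the methoxy side to give 6, the γ-carbon of 5 adds at the aryne carbon remote from the more strongly directing methoxy group, and the aryl anion next to OMe closes ring B by acyl substitution on the amide, so that loss of LiNEt2 and tautomerisation give the naphthol with the second bromine kept at C-5.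

Step 3
Reactants: 7 5-bromo-8-methoxy-3-methylnaphthalen-1-ol
Product: 8 1-bromo-4,5-dimethoxy-7-methylnaphthalene
Conditions: MeI (1.5 equiv), K2CO3, DMF, rt → 40 °C
Reagents that add atoms: iodomethane, CI
Why: Williamson ether synthesis, in which the naphtholate is O-methylated by SN2 attack on MeI and the aryl bromide is inert to K2CO3.

Step 4
Reactants: 8 1-bromo-4,5-dimethoxy-7-methylnaphthalene
Product: 9 2-(4,5-dimethoxy-7-methylnaphthalen-1-yl)-4,4,5,5-tetramethyl-1,3,2-dioxaborolane
Conditions: B2pin2 (1.2 equiv), Pd(dppf)Cl2 (3 mol %), KOAc (3 equiv), 1,4-dioxane, 90 °C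
Reagents that add atoms: bis(pinacolato)diboron, CC1(C)OB(OC1(C)C)B1OC(C)(C)C(C)(C)O1
Why: Miyaura borylation, in which zerovalent palladium inserts into the only carbon–bromine bond and KOAc mediates transfer of Bpin, under conditions that leave the aryl methyl ethers untouched.

Step 5
Reactants: 10 1-(2,6-dihydroxyphenyl)ethanone (2',6'-dihydroxyacetophenone)
Product: 11 1-(2,6-dihydroxy-3-iodophenyl)ethanone
Conditions: NIS (1.0 equiv), MeCN, 0 °C → rt, dark
Reagents that add atoms: N-iodosuccinimide, O=C1CCC(=O)N1I
Why: Electrophilic aromatic iodination, in which C-3 is ortho to one hydroxyl and para to the other (C-3 and C-5 are equivalent by symmetry and C-4 is meta to both), so one equivalent of NIS gives a single mono-iodide.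

Step 6
Reactants: 11 1-(2,6-dihydroxy-3-iodophenyl)ethanone
Product: 12 2-acetyl-3-hydroxy-4-iodophenyl trifluoromethanesulfonate
Conditions: Tf2O (1.05 equiv), pyridine (2.5 equiv), CH2Cl2, −78 → 0 °C
Reagents that add atoms: trifluoromethanesulfonic anhydride, O=S(=O)(OS(=O)(=O)C(F)(F)F)C(F)(F)F
Why: Regioselective O-sulfonylation, in which the 2-OH is wedged between iodine and the acetyl group and held in the stronger hydrogen bond to the carbonyl oxygen, so the freer and less hindered 6-OH is triflated.

Step 7
Reactants: 9 2-(4,5-dimethoxy-7-methylnaphthalen-1-yl)-4,4,5,5-tetramethyl-1,3,2-dioxaborolane; 12 2-acetyl-3-hydroxy-4-iodophenyl trifluoromethanesulfonate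
Product: 13 2-acetyl-4-(4,5-dimethoxy-7-methylnaphthalen-1-yl)-3-hydroxyphenyl trifluoromethanesulfonate
Conditions: 9 (1.05 equiv), Pd(PPh3)4 (5 mol %), K3PO4 (3 equiv), 1,4-dioxane/H2O 10:1, 60 °C
Reagents that add atoms: none
Why: Chemoselective Suzuki–Miyaura coupling, in which Pd(PPh3)4 inserts into the aryl iodide much faster than into the aryl triflate at 60 °C, so the biaryl bond forms only next to the free phenol, and the new axis is configurationally labile and needs no stereocontrol.

Step 8
Reactants: 13 2-acetyl-4-(4,5-dimethoxy-7-methylnaphthalen-1-yl)-3-hydroxyphenyl trifluoromethanesulfonate; 14 propyne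
Product: 17 dioncophylleine D, via alkynyl ketone 15 (not isolated), via ketimine 16 (not isolated)
Conditions: 14 (5 equiv), Pd(PPh3)2Cl2 (5 mol %), CuI (10 mol %), Et3N, DMF, sealed tube, 60 °C; then NH3 (7 M in MeOH, excess), sealed tube, 110 °C
Reagents that add atoms: ammonia, N
Why: Sonogashira coupling of the ketone-activated aryl triflate gives 15, after which a tandem imination–annulation takes place, in which ammonia condenses with the ortho-hydroxyaryl ketone to 16 and its nitrogen adds 6-endo-dig to the alkyne (helped by the copper and palladium salts still present) to give the aromatic isoquinoline with no stereocentre formed.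

**Compound list**
1 | 3-methylbut-2-enoyl chloride | CC(C)=CC(=O)Cl | starting material
2 | diethylamine | CCNCC | starting material
3 | N,N-diethyl-3-methylbut-2-enamide | CCN(CC)C(=O)C=C(C)C | intermediate
4 | 2,4-dibromoanisole | COc1ccc(Br)cc1Br | starting material
5 | lithium 1-(diethylamino)-3-methylbuta-1,3-dien-1-olate (dienolate of 3) | [Li+].[O-]C(=CC(C)=C)N(CC)CC | intermediate
6 | 3-bromo-6-methoxybenzyne (1-bromo-4-methoxy-2,3-didehydrobenzene) | COC1=CC=C(Br)C#C1 | intermediate
7 | 5-bromo-8-methoxy-3-methylnaphthalen-1-ol | COc1ccc(Br)c2cc(C)cc(O)c12 | intermediate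
8 | 1-bromo-4,5-dimethoxy-7-methylnaphthalene | COc1ccc(Br)c2cc(C)cc(OC)c12 | intermediate
9 | 2-(4,5-dimethoxy-7-methylnaphthalen-1-yl)-4,4,5,5-tetramethyl-1,3,2-dioxaborolane | COc1ccc(B3OC(C)(C)C(C)(C)O3)c2cc(C)cc(OC)c12 | intermediate
10 | 1-(2,6-dihydroxyphenyl)ethanone | CC(=O)c1c(O)cccc1O | starting material
11 | 1-(2,6-dihydroxy-3-iodophenyl)ethanone | CC(=O)c1c(O)ccc(I)c1O | intermediate
12 | 2-acetyl-3-hydroxy-4-iodophenyl trifluoromethanesulfonate | CC(=O)c1c(OS(=O)(=O)C(F)(F)F)ccc(I)c1O | intermediate
13 | 2-acetyl-4-(4,5-dimethoxy-7-methylnaphthalen-1-yl)-3-hydroxyphenyl trifluoromethanesulfonate | CC(=O)c1c(OS(=O)(=O)C(F)(F)F)ccc(-c2ccc(OC)c3c(OC)cc(C)cc23)c1O | intermediate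
14 | propyne | CC#C | starting material
15 | 1-[3-(4,5-dimethoxy-7-methylnaphthalen-1-yl)-2-hydroxy-6-(prop-1-yn-1-yl)phenyl]ethanone | CC#Cc1ccc(-c2ccc(OC)c3c(OC)cc(C)cc23)c(O)c1C(C)=O | intermediate
16 | 6-(4,5-dimethoxy-7-methylnaphthalen-1-yl)-2-(1-iminoethyl)-3-(prop-1-yn-1-yl)phenol | CC#Cc1ccc(-c2ccc(OC)c3c(OC)cc(C)cc23)c(O)c1C(C)=N | intermediate
17 | dioncophylleine D, 7-(4,5-dimethoxy-7-methylnaphthalen-1-yl)-1,3-dimethylisoquinolin-8-ol | COc1ccc(-c2ccc3cc(C)nc(C)c3c2O)c2cc(C)cc(OC)c12 | target

**Step count**
- Total step count: 8.
- Longest linear sequence: 6 steps (1, 2, 3, 4, 7, 8). The acetophenone branch (5, 6) joins at step 7.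

**The three steps most likely to fail**

*First risk, step 2 (aryne annulation).*
- Two selectivities must both go the right way. One is the direction of LiBr loss from lithiated 4. The other is the site of attack on aryne 6, where methoxy and bromine steer in opposite senses.
- LiN(iPr)2 can also add to the aryne.
- The fallback sets out from 3 and comes back at 7. It introduces the bromine only after the ring has been built.
- Dienolate 5 is combined with 3-methoxybenzyne F1, made in the flask from bought 3-bromoanisole and LiN(iPr)2 in THF. Here methoxy is the only director, and the product is 8-methoxy-3-methylnaphthalen-1-ol F2.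
- Ac2O and pyridine give 8-methoxy-3-methylnaphthalen-1-yl acetate F3, in which ring B is deactivated.
- NBS in MeCN at 0 °C then brominates ring A para to its methoxy group and gives 5-bromo-8-methoxy-3-methylnaphthalen-1-yl acetate F4.
- K2CO3 in MeOH removes the acetyl group and delivers 7.

*Second risk, step 6 (which hydroxyl is triflated).*
- If the 2-OH competes, the wrong triflate leads in the end to the 5-aryl isomer of the target.
- The fallback sets out from 11 and comes back at 13, without passing through 12, by changing the order of bond formation.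
- Compound 11 is coupled directly with boronate 9 (Pd(OAc)2, SPhos, K3PO4, 1,4-dioxane/H2O, 80 °C). This gives 1-[3-(4,5-dimethoxy-7-methylnaphthalen-1-yl)-2,6-dihydroxyphenyl]ethanone F5.
- Tf2O and pyridine in CH2Cl2 then triflate the 6-OH alone, because the 2-OH now lies between the acetyl group and the bulky naphthyl group. The product is 13.
- This order also removes any competition between iodide and triflate in the coupling.

*Third risk, step 8 (telescoped alkynylation and ring closure).*
- Two things can let the sequence stall or give side products on the most valuable intermediate. The gas coupling runs on a substrate with a free phenol. Imine formation must occur at a ketone flanked on both sides.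
- The fallback sets out from 13 and comes back at 17. It closes the ring through oxygen first.
- A base-free Stille coupling of 13 with tributyl(prop-1-ynyl)stannane (Pd(PPh3)4, LiCl, 1,4-dioxane, 90 °C) gives 15, which is now isolated.
- HBF4·OEt2 with AgBF4 (5 mol %) in AcOH makes the carbonyl oxygen add 6-endo to the alkyne. This gives 7-(4,5-dimethoxy-7-methylnaphthalen-1-yl)-8-hydroxy-1,3-dimethylisochromenylium tetrafluoroborate F6.
- NH3 in MeOH at rt then exchanges the ring oxygen for nitrogen (pyrylium-to-pyridine conversion) and gives 17.

**Further compounds**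
F1 | step 2 | 3-methoxybenzyne (1-methoxy-2,3-didehydrobenzene) | COC1=CC=CC#C1
F2 | step 2 | 8-methoxy-3-methylnaphthalen-1-ol | COc1cccc2cc(C)cc(O)c12
F3 | step 2 | 8-methoxy-3-methylnaphthalen-1-yl acetate | COc1cccc2cc(C)cc(OC(C)=O)c12
F4 | step 2 | 5-bromo-8-methoxy-3-methylnaphthalen-1-yl acetate | COc1ccc(Br)c2cc(C)cc(OC(C)=O)c12
F5 | step 6 | 1-[3-(4,5-dimethoxy-7-methylnaphthalen-1-yl)-2,6-dihydroxyphenyl]ethanone | CC(=O)c1c(O)ccc(-c2ccc(OC)c3c(OC)cc(C)cc23)c1O
F6 | step 8 | 7-(4,5-dimethoxy-7-methylnaphthalen-1-yl)-8-hydroxy-1,3-dimethylisochromenylium tetrafluoroborate | Cc1cc2ccc(-c3ccc(OC)c4c(OC)cc(C)cc34)c(O)c2c(C)[o+]1.F[B-](F)(F)F
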